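**Plan**

1. Prostaglandin numbering (C1–C20) is used throughout. The C15 ketone is traced back to an allylic alcohol, the 5Z alkene is cut by a Wittig disconnection (C5=C6), and the C9 hydroxyl and C6 are tied up as a γ-lactone fused to the cyclopentane.
2. Enabling feature: ring carbon C9 and side-chain carbon C6 can both be carbonyl carbons, 1,4 to each other through C8 and C7. The ring bond C8–C9 is therefore cut to a C9 acyl radical (from a phenyl selenoester) and a C8=C7–C6 enoate.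
3. The open chain is then cut at C7=C8 (stabilised Wittig), C11–C12 (syn aldol) and C13=C14 (cross-metathesis).
4. Forward: metathesis joins the ω-chain to a butenoyl imide, the aldol adds C9–C11, a Wittig adds C6–C7, the radical closure forms the cyclopentane (C8–C12, the only carbocycle), the lactone follows as a temporary second ring, and a second Wittig adds C1–C5.
5. Stereochemistry: C11 and C12 come from the boron aldol of an (S)-4-benzyloxazolidinone imide, C8 from the chair-like 5-exo transition state, C9 from β-face hydride delivery, 13E from metathesis and 5Z from the unstabilised ylide.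

Key step: step 13

Remark: (S)-oct-1-en-3-ol (1) is assumed to be purchasable in enantiopure form. C15 is oxidised in the last step, so its configuration is fixed as S only to keep every intermediate a single diastereomer. TBS = tert-butyldimethylsilyl and PMB = 4-methoxybenzyl; TBSO and PMBO denote the corresponding ethers.

**Route**

Step 1
Reactants: 1 (S)-oct-1-en-3-ol
Product: 2 (S)-3-(TBSO)oct-1-ene
Conditions: TBSCl, imidazole, DMF, rt
Reagents that add atoms: tert-butyldimethylsilyl chloride, CC(C)(C)[Si](C)(C)Cl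
Why: Routine imidazole-promoted silylation of a secondary allylic alcohol, which leaves the C15 centre untouched.

Step 2
Reactants: 3 but-3-enoic acid; 4 (S)-4-benzyl-1,3-oxazolidin-2-one
Product: 6 (S)-4-benzyl-3-(but-3-enoyl)-1,3-oxazolidin-2-one, via mixed pivalic anhydride 5 (not isolated)
Conditions: PivCl, Et3N, THF, −20 °C; then 4, LiCl, −20 °C → rt
Reagents that add atoms: none
Why: N-acylation of the oxazolidinone through a mixed pivalic anhydride with LiCl/Et3N, which avoids the strong base that would pull the β,γ-alkene into conjugation.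

Step 3
Reactants: 6 (S)-4-benzyl-3-(but-3-enoyl)-1,3-oxazolidin-2-one; 2 (S)-3-(TBSO)oct-1-ene
Product: 7 (S)-4-benzyl-3-[(3E,5S)-5-(TBSO)dec-3-enoyl]-1,3-oxazolidin-2-one
Conditions: 2 (3 equiv), second-generation Hoveyda–Grubbs catalyst RuCl2(H2IMes)(=CH–C6H4–2-Oi-Pr) (5 mol%), 1,4-benzoquinone (10 mol%), CH2Cl2, 40 °C
Reagents that add atoms: none
Why: Olefin cross-metathesis between an unhindered terminal alkene and an excess of a slowly homodimerising allylic silyl ether should give the E alkene under thermodynamic control, with benzoquinone suppressing alkene migration by ruthenium hydrides.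

Step 4
Reactants: 8 propane-1,3-diol
Product: 9 3-(PMBO)propan-1-ol
Conditions: 8 (3 equiv), NaH (1 equiv), THF/DMF, 0 °C; PMBCl, Bu4NI (cat.), rt
Reagents that add atoms: 4-methoxybenzyl chloride, COc1ccc(CCl)cc1
Why: Williamson etherification in which the excess of diol favours mono-alkylation.

Step 5
Reactants: 9 3-(PMBO)propan-1-ol
Product: 10 3-(PMBO)propanal
Conditions: TEMPO (10 mol%), PhI(OAc)2, CH2Cl2, rt
Reagents that add atoms: none
Why: Nitroxyl-catalysed oxidation with PhI(OAc)2 stops at the aldehyde in dry CH2Cl2 and is non-basic, so the β-alkoxy aldehyde should not lose 4-methoxybenzyl alcohol.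

Step 6
Reactants: 7 (S)-4-benzyl-3-[(3E,5S)-5-(TBSO)dec-3-enoyl]-1,3-oxazolidin-2-one; 10 3-(PMBO)propanal
Product: 13 (S)-4-benzyl-3-[(2S,3E,5S)-5-(TBSO)-2-[(1R)-1-hydroxy-3-(PMBO)propyl]dec-3-enoyl]-1,3-oxazolidin-2-one, via dibutylboron enolate 11 (not isolated), via dibutylboron aldolate 12 (not isolated)
Conditions: Bu2BOTf, i-Pr2NEt, CH2Cl2, −78 → 0 °C; 10, −78 → 0 °C; pH 7 buffer, MeOH, H2O2, 0 °C
Reagents that add atoms: none
Why: Evans syn aldol, in which the Z boron enolate reacts through its α-carbon (C12) in a closed chair transition state and the benzyl group of the (S)-auxiliary blocks one enolate face, setting C12 and C11 (11R) syn in one operation.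

Step 7
Reactants: 13 (S)-4-benzyl-3-[(2S,3E,5S)-5-(TBSO)-2-[(1R)-1-hydroxy-3-(PMBO)propyl]dec-3-enoyl]-1,3-oxazolidin-2-one
Product: 14 (S)-4-benzyl-3-[(2S,3E,5S)-5-(TBSO)-2-[(1R)-1-(TBSO)-3-(PMBO)propyl]dec-3-enoyl]-1,3-oxazolidin-2-one
Conditions: TBSOTf, 2,6-lutidine, CH2Cl2, −78 → 0 °C
Reagents that add atoms: tert-butyldimethylsilyl trifluoromethanesulfonate, CC(C)(C)[Si](C)(C)OS(=O)(=O)C(F)(F)F
Why: Silyl triflate with a hindered pyridine base silylates the hindered aldol hydroxyl without retro-aldol cleavage or epimerisation at C12.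

Step 8
Reactants: 14 (S)-4-benzyl-3-[(2S,3E,5S)-5-(TBSO)-2-[(1R)-1-(TBSO)-3-(PMBO)propyl]dec-3-enoyl]-1,3-oxazolidin-2-one
Product: 15 (2R,3E,5S)-5-(TBSO)-2-[(1R)-1-(TBSO)-3-(PMBO)propyl]dec-3-en-1-ol
Conditions: LiBH4, MeOH (1 equiv), THF, 0 °C
Reagents that add atoms: none
Why: Reductive cleavage of the N-acyl oxazolidinone by borohydride gives the C8 primary alcohol and releases the auxiliary without enolising C12.

Step 9
Reactants: 15 (2R,3E,5S)-5-(TBSO)-2-[(1R)-1-(TBSO)-3-(PMBO)propyl]dec-3-en-1-ol; 16 methyl (triphenyl-λ5-phosphanylidene)acetate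
Product: 18 methyl (2E,4R,5E,7S)-7-(TBSO)-4-[(1R)-1-(TBSO)-3-(PMBO)propyl]dodeca-2,5-dienoate, via aldehyde 17 (not isolated)
Conditions: Dess–Martin periodinane, NaHCO3, CH2Cl2, 0 °C → rt; then 16 (3 equiv), rt
Reagents that add atoms: none
Why: Buffered periodinane oxidation followed in the same flask by a Wittig reaction with the stabilised ylide should give the E enoate, and trapping the α-stereogenic β,γ-unsaturated aldehyde at once keeps C12 from epimerising or the alkene from conjugating.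

Step 10
Reactants: 18 methyl (2E,4R,5E,7S)-7-(TBSO)-4-[(1R)-1-(TBSO)-3-(PMBO)propyl]dodeca-2,5-dienoate
Product: 19 methyl (2E,4R,5E,7S)-7-(TBSO)-4-[(1R)-1-(TBSO)-3-hydroxypropyl]dodeca-2,5-dienoate
Conditions: DDQ, CH2Cl2/pH 7 buffer, 0 °C
Reagents that add atoms: none
Why: Oxidative cleavage of the electron-rich benzyl ether by DDQ is neutral, so the silyl ethers, both alkenes and the base-sensitive hydroxy enoate (prone to oxa-Michael closure) should survive.

Step 11
Reactants: 19 methyl (2E,4R,5E,7S)-7-(TBSO)-4-[(1R)-1-(TBSO)-3-hydroxypropyl]dodeca-2,5-dienoate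
Product: 21 (3R,4R,5E,7S)-3,7-bis(TBSO)-4-[(1E)-3-methoxy-3-oxoprop-1-enyl]dodec-5-enoic acid, via aldehyde 20 (not isolated)
Conditions: TEMPO (20 mol%), PhI(OAc)2 (2.2 equiv), MeCN/H2O, rt
Reagents that add atoms: water, O
Why: Nitroxyl-catalysed oxidation in aqueous acetonitrile takes the primary alcohol through the aldehyde hydrate to the acid near neutrality, so the C11 silyloxy group β to the new carbonyl is not eliminated.

Step 12
Reactants: 21 (3R,4R,5E,7S)-3,7-bis(TBSO)-4-[(1E)-3-methoxy-3-oxoprop-1-enyl]dodec-5-enoic acid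
Product: 22 Se-phenyl (3R,4R,5E,7S)-3,7-bis(TBSO)-4-[(1E)-3-methoxy-3-oxoprop-1-enyl]dodec-5-eneselenoate
Conditions: PhSeSePh, Bu3P (premixed), CH2Cl2, rt
Reagents that add atoms: diphenyl diselenide, c1ccc(cc1)[Se][Se]c1ccccc1
Why: Phosphine/diselenide selenoesterification activates the acid as an acyloxyphosphonium ion that phenylselenolate captures under neutral conditions.

Step 13
Reactants: 22 Se-phenyl (3R,4R,5E,7S)-3,7-bis(TBSO)-4-[(1E)-3-methoxy-3-oxoprop-1-enyl]dodec-5-eneselenoate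
Product: 23 methyl 2-[(1R,2R,3R)-3-(TBSO)-2-[(1E,3S)-3-(TBSO)oct-1-enyl]-5-oxocyclopentyl]acetate
Conditions: Bu3SnH (1.3 equiv, slow addition), AIBN (cat.), benzene (0.01 M), 80 °C
Reagents that add atoms: none
Why: The tributyltin radical abstracts the phenylselanyl group from 22 to give the nucleophilic C9 acyl radical, which adds to C8, the electron-poor β-carbon of the C8=C7–C6 enoate, and the resulting α-ester radical at C7 takes hydrogen from Bu3SnH to carry the chain. The closest known reaction type is the tin hydride-mediated cyclisation of acyl radicals from phenyl selenoesters onto α,β-unsaturated esters to give cycloalkanones. The cyclopentanone (ring carbons C8–C12) closes in the 5-exo-trig mode, which should outrun both decarbonylation of a primary-alkyl acyl radical and its reduction to the aldehyde at low stannane concentration. The new C8 stereocentre is controlled by the chair-like transition state in which the C12 alkenyl and C11 silyloxy groups sit pseudo-equatorial, placing the C8 acetate arm trans to C12 and cis to the C11 oxygen (8R). The step needs chemoselectivity for the enoate over the C13=C14 alkene, which is also 5-exo-disposed; polarity matching of the acyl radical with the acrylate, against an unactivated alkene shielded by the C15 silyl ether, should secure it. The neutral medium keeps the C11 silyloxy group, β to the selenoester and to the new ketone, from eliminating.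

Step 14
Reactants: 23 methyl 2-[(1R,2R,3R)-3-(TBSO)-2-[(1E,3S)-3-(TBSO)oct-1-enyl]-5-oxocyclopentyl]acetate
Product: 25 (3aR,4R,5R,6aS)-5-(TBSO)-4-[(1E,3S)-3-(TBSO)oct-1-enyl]hexahydro-2H-cyclopenta[b]furan-2-one, via 9α-hydroxy ester 24 (not isolated)
Conditions: LiBH(s-Bu)3, THF, −78 °C; pH 7 buffer; then PPTS (cat.), CH2Cl2, rt
Reagents that add atoms: none
Why: Diastereoselective ketone reduction in which the bulky borohydride attacks C9 from the β face, away from the C8 arm and the C11 silyloxy group, gives the 9α-alcohol (9S), which is cis to the acetate arm and lactonises.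

Step 15
Reactants: 25 (3aR,4R,5R,6aS)-5-(TBSO)-4-[(1E,3S)-3-(TBSO)oct-1-enyl]hexahydro-2H-cyclopenta[b]furan-2-one
Product: 26 (3aR,4R,5R,6aS)-5-(TBSO)-4-[(1E,3S)-3-(TBSO)oct-1-enyl]hexahydro-2H-cyclopenta[b]furan-2-ol (both anomers)
Conditions: i-Bu2AlH, toluene, −78 °C
Reagents that add atoms: none
Why: Partial reduction of a γ-lactone to the lactol, in which the tetrahedral aluminium alkoxide is stable at −78 °C and stops the reduction at the aldehyde level.

Step 16
Reactants: 26 (3aR,4R,5R,6aS)-5-(TBSO)-4-[(1E,3S)-3-(TBSO)oct-1-enyl]hexahydro-2H-cyclopenta[b]furan-2-ol; 27 (4-carboxybutyl)triphenylphosphonium bromide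
Product: 29 (5Z)-7-[(1R,2R,3R,5S)-3-(TBSO)-2-[(1E,3S)-3-(TBSO)oct-1-enyl]-5-hydroxycyclopentyl]hept-5-enoic acid (11,15-bis-TBS ether of PGF2α), via phosphorus ylide 28 (not isolated)
Conditions: KOt-Bu, THF, 0 °C → rt; add 26, rt; cold dilute aq. HCl to pH 4
Reagents that add atoms: none
Why: Wittig reaction of the unstabilised ylide with the open hydroxy aldehyde form of the lactol should give the 5Z alkene under kinetic control.

Step 17
Reactants: 29 (5Z)-7-[(1R,2R,3R,5S)-3-(TBSO)-2-[(1E,3S)-3-(TBSO)oct-1-enyl]-5-hydroxycyclopentyl]hept-5-enoic acid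
Product: 30 (5Z)-7-[(1R,2R,3R,5S)-3,5-dihydroxy-2-[(1E,3S)-3-hydroxyoct-1-enyl]cyclopentyl]hept-5-enoic acid (PGF2α)
Conditions: aq. HF, MeCN, 0 °C → rt
Reagents that add atoms: none
Why: Fluoride-driven cleavage of both silyl ethers; the 9,11-diol framework has no β-hydroxy ketone and should tolerate the acidic medium.

Step 18
Reactants: 30 (5Z)-7-[(1R,2R,3R,5S)-3,5-dihydroxy-2-[(1E,3S)-3-hydroxyoct-1-enyl]cyclopentyl]hept-5-enoic acid
Product: 31 (5Z)-7-[(1R,2R,3R,5S)-3,5-dihydroxy-2-[(1E)-3-oxooct-1-enyl]cyclopentyl]hept-5-enoic acid (15-keto-PGF2α)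
Conditions: DDQ, 1,4-dioxane, rt
Reagents that add atoms: none
Why: Chemoselective allylic oxidation, since DDQ abstracts hydride only from the allylic carbinol C15 and should leave the saturated C9 and C11 alcohols alone.

**Compound list**

1 | (S)-oct-1-en-3-ol | CCCCC[C@H](O)C=C | starting material
2 | (S)-3-(TBSO)oct-1-ene | CCCCC[C@H](O[Si](C)(C)C(C)(C)C)C=C | intermediate
3 | but-3-enoic acid | C=CCC(=O)O | starting material
4 | (S)-4-benzyl-1,3-oxazolidin-2-one | O=C1N[C@@H](Cc2ccccc2)CO1 | starting material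
5 | but-3-enoic pivalic anhydride | C=CCC(=O)OC(=O)C(C)(C)C | intermediate
6 | (S)-4-benzyl-3-(but-3-enoyl)-1,3-oxazolidin-2-one | C=CCC(=O)N1[C@@H](Cc2ccccc2)COC1=O | intermediate
7 | (S)-4-benzyl-3-[(3E,5S)-5-(TBSO)dec-3-enoyl]-1,3-oxazolidin-2-one | CCCCC[C@H](O[Si](C)(C)C(C)(C)C)/C=C/CC(=O)N1[C@@H](Cc2ccccc2)COC1=O | intermediate
8 | propane-1,3-diol | OCCCO | starting material
9 | 3-(PMBO)propan-1-ol | COc1ccc(COCCCO)cc1 | intermediate
10 | 3-(PMBO)propanal | COc1ccc(COCCC=O)cc1 | intermediate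
11 | dibutylboron (Z)-enolate of 7 | CCCCC[C@H](O[Si](C)(C)C(C)(C)C)/C=C/C=C(\OB(CCCC)CCCC)N1[C@@H](Cc2ccccc2)COC1=O | intermediate
12 | O-dibutylboryl aldolate of 13 | CCCCC[C@H](O[Si](C)(C)C(C)(C)C)/C=C/[C@H](C(=O)N1[C@@H](Cc2ccccc2)COC1=O)[C@H](OB(CCCC)CCCC)CCOCc1ccc(OC)cc1 | intermediate
13 | (S)-4-benzyl-3-[(2S,3E,5S)-5-(TBSO)-2-[(1R)-1-hydroxy-3-(PMBO)propyl]dec-3-enoyl]-1,3-oxazolidin-2-one | CCCCC[C@H](O[Si](C)(C)C(C)(C)C)/C=C/[C@H](C(=O)N1[C@@H](Cc2ccccc2)COC1=O)[C@H](O)CCOCc1ccc(OC)cc1 | intermediate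
14 | (S)-4-benzyl-3-[(2S,3E,5S)-5-(TBSO)-2-[(1R)-1-(TBSO)-3-(PMBO)propyl]dec-3-enoyl]-1,3-oxazolidin-2-one | CCCCC[C@H](O[Si](C)(C)C(C)(C)C)/C=C/[C@H](C(=O)N1[C@@H](Cc2ccccc2)COC1=O)[C@H](O[Si](C)(C)C(C)(C)C)CCOCc1ccc(OC)cc1 | intermediate
15 | (2R,3E,5S)-5-(TBSO)-2-[(1R)-1-(TBSO)-3-(PMBO)propyl]dec-3-en-1-ol | CCCCC[C@H](O[Si](C)(C)C(C)(C)C)/C=C/[C@H](CO)[C@H](O[Si](C)(C)C(C)(C)C)CCOCc1ccc(OC)cc1 | intermediate
16 | methyl (triphenyl-λ5-phosphanylidene)acetate | COC(=O)C=P(c1ccccc1)(c1ccccc1)c1ccccc1 | starting material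
17 | (2S,3E,5S)-5-(TBSO)-2-[(1R)-1-(TBSO)-3-(PMBO)propyl]dec-3-enal | CCCCC[C@H](O[Si](C)(C)C(C)(C)C)/C=C/[C@H](C=O)[C@H](O[Si](C)(C)C(C)(C)C)CCOCc1ccc(OC)cc1 | intermediate
18 | methyl (2E,4R,5E,7S)-7-(TBSO)-4-[(1R)-1-(TBSO)-3-(PMBO)propyl]dodeca-2,5-dienoate | CCCCC[C@H](O[Si](C)(C)C(C)(C)C)/C=C/[C@H](/C=C/C(=O)OC)[C@H](O[Si](C)(C)C(C)(C)C)CCOCc1ccc(OC)cc1 | intermediate
19 | methyl (2E,4R,5E,7S)-7-(TBSO)-4-[(1R)-1-(TBSO)-3-hydroxypropyl]dodeca-2,5-dienoate | CCCCC[C@H](O[Si](C)(C)C(C)(C)C)/C=C/[C@H](/C=C/C(=O)OC)[C@H](O[Si](C)(C)C(C)(C)C)CCO | intermediate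
20 | methyl (2E,4R,5E,7S)-7-(TBSO)-4-[(1R)-1-(TBSO)-3-oxopropyl]dodeca-2,5-dienoate | CCCCC[C@H](O[Si](C)(C)C(C)(C)C)/C=C/[C@H](/C=C/C(=O)OC)[C@H](O[Si](C)(C)C(C)(C)C)CC=O | intermediate
21 | (3R,4R,5E,7S)-3,7-bis(TBSO)-4-[(1E)-3-methoxy-3-oxoprop-1-enyl]dodec-5-enoic acid | CCCCC[C@H](O[Si](C)(C)C(C)(C)C)/C=C/[C@H](/C=C/C(=O)OC)[C@H](O[Si](C)(C)C(C)(C)C)CC(=O)O | intermediate
22 | Se-phenyl (3R,4R,5E,7S)-3,7-bis(TBSO)-4-[(1E)-3-methoxy-3-oxoprop-1-enyl]dodec-5-eneselenoate | CCCCC[C@H](O[Si](C)(C)C(C)(C)C)/C=C/[C@H](/C=C/C(=O)OC)[C@H](O[Si](C)(C)C(C)(C)C)CC(=O)[Se]c1ccccc1 | intermediate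
23 | methyl 2-[(1R,2R,3R)-3-(TBSO)-2-[(1E,3S)-3-(TBSO)oct-1-enyl]-5-oxocyclopentyl]acetate | CCCCC[C@H](O[Si](C)(C)C(C)(C)C)/C=C/[C@@H]1[C@@H](CC(=O)OC)C(=O)C[C@H]1O[Si](C)(C)C(C)(C)C | intermediate
24 | methyl 2-[(1R,2R,3R,5S)-3-(TBSO)-2-[(1E,3S)-3-(TBSO)oct-1-enyl]-5-hydroxycyclopentyl]acetate | CCCCC[C@H](O[Si](C)(C)C(C)(C)C)/C=C/[C@@H]1[C@@H](CC(=O)OC)[C@@H](O)C[C@H]1O[Si](C)(C)C(C)(C)C | intermediate
25 | (3aR,4R,5R,6aS)-5-(TBSO)-4-[(1E,3S)-3-(TBSO)oct-1-enyl]hexahydro-2H-cyclopenta[b]furan-2-one | CCCCC[C@H](O[Si](C)(C)C(C)(C)C)/C=C/[C@@H]1[C@H]2CC(=O)O[C@H]2C[C@H]1O[Si](C)(C)C(C)(C)C | intermediate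
26 | (3aR,4R,5R,6aS)-5-(TBSO)-4-[(1E,3S)-3-(TBSO)oct-1-enyl]hexahydro-2H-cyclopenta[b]furan-2-ol | CCCCC[C@H](O[Si](C)(C)C(C)(C)C)/C=C/[C@@H]1[C@H]2CC(O)O[C@H]2C[C@H]1O[Si](C)(C)C(C)(C)C | intermediate
27 | (4-carboxybutyl)triphenylphosphonium bromide | OC(=O)CCCC[P+](c1ccccc1)(c1ccccc1)c1ccccc1.[Br-] | starting material
28 | potassium 5-(triphenyl-λ5-phosphanylidene)pentanoate | [K+].[O-]C(=O)CCCC=P(c1ccccc1)(c1ccccc1)c1ccccc1 | intermediate
29 | (5Z)-7-[(1R,2R,3R,5S)-3-(TBSO)-2-[(1E,3S)-3-(TBSO)oct-1-enyl]-5-hydroxycyclopentyl]hept-5-enoic acid | CCCCC[C@H](O[Si](C)(C)C(C)(C)C)/C=C/[C@@H]1[C@@H](C/C=C\CCCC(=O)O)[C@@H](O)C[C@H]1O[Si](C)(C)C(C)(C)C | intermediate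
30 | PGF2α, (5Z)-7-[(1R,2R,3R,5S)-3,5-dihydroxy-2-[(1E,3S)-3-hydroxyoct-1-enyl]cyclopentyl]hept-5-enoic acid | CCCCC[C@H](O)/C=C/[C@@H]1[C@@H](C/C=C\CCCC(=O)O)[C@@H](O)C[C@H]1O | intermediate
31 | 15-keto-PGF2α, (5Z)-7-[(1R,2R,3R,5S)-3,5-dihydroxy-2-[(1E)-3-oxooct-1-enyl]cyclopentyl]hept-5-enoic acid | CCCCCC(=O)/C=C/[C@@H]1[C@@H](C/C=C\CCCC(=O)O)[C@@H](O)C[C@H]1O | target

**Count and risks**

Total step count: 18. Longest linear sequence: 15 steps (steps 2, 3 and 6–18; the branches through steps 1 and 3 or through steps 4 and 5 are equally long).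

Steps most likely to fail:

1. Step 13. The acyl radical may close onto the C13=C14 alkene instead of the enoate, may be reduced to the aldehyde before it cyclises, or may close with poor control at C8. Fallback: set out from alcohol 19 and oxidise it with Dess–Martin periodinane only as far as aldehyde 20, isolated this time. The same C8–C9 bond is then closed by ketyl–olefin cyclisation with SmI2 (THF, MeOH, −78 °C). The C9 ketyl radical anion adds 5-exo to C8 of the enoate and is essentially inert towards an unactivated alkene. This should give methyl 2-[(1R,2R,3R)-3-(TBSO)-2-[(1E,3S)-3-(TBSO)oct-1-enyl]-5-hydroxycyclopentyl]acetate F1 as either C9 epimer. Dess–Martin oxidation of F1 comes back to the route at ketone 23.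

2. Step 3. The cross-metathesis may stall on the hindered allylic silyl ether, be overtaken by homodimerisation of 6, or be spoiled by ruthenium hydride-induced migration of the β,γ-alkene into conjugation with the imide. Fallback: set out from alkene 2. Hydroboration with 9-BBN gives 9-[(3R)-3-(TBSO)octyl]-9-borabicyclo[3.3.1]nonane F2 (R only through a change in substituent priorities), and NaOH/H2O2 then gives (S)-3-(TBSO)octan-1-ol F3. TEMPO/PhI(OAc)2 gives (S)-3-(TBSO)octanal F4. Deconjugative Knoevenagel–Doebner condensation with malonic acid (Et3N, 90 °C) proceeds through 2-[(3S)-3-(TBSO)octylidene]propanedioic acid F5 and decarboxylation to (3E,5S)-5-(TBSO)dec-3-enoic acid F6. Activation as (3E,5S)-5-(TBSO)dec-3-enoic pivalic anhydride F7 and acylation of 4 under the conditions of step 2 comes back to the route at imide 7.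

3. Step 6. The dienolate may react through its γ-carbon, enolisation may cause vinylogous loss of silanol or drift of the alkene into conjugation, and the β-alkoxy aldehyde may eliminate. Fallback: set out from the simple imide 6 and aldehyde 10 and run the same boron aldol before the ω-chain is attached. The dibutylboron (Z)-enolate of 6 F8 and the O-dibutylboryl aldolate F9 lead to (S)-4-benzyl-3-[(2S,3R)-2-ethenyl-3-hydroxy-5-(PMBO)pentanoyl]-1,3-oxazolidin-2-one F10. TBSOTf/2,6-lutidine gives (S)-4-benzyl-3-[(2S,3R)-2-ethenyl-3-(TBSO)-5-(PMBO)pentanoyl]-1,3-oxazolidin-2-one F11. Cross-metathesis of F11 with an excess of 2 (same ruthenium catalyst as in step 3) comes back to the route at 14.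

**Further compounds**

F1 | step 13 | methyl 2-[(1R,2R,3R)-3-(TBSO)-2-[(1E,3S)-3-(TBSO)oct-1-enyl]-5-hydroxycyclopentyl]acetate (C9 epimers) | CCCCC[C@H](O[Si](C)(C)C(C)(C)C)/C=C/[C@@H]1[C@@H](CC(=O)OC)C(O)C[C@H]1O[Si](C)(C)C(C)(C)C
F2 | step 3 | 9-[(3R)-3-(TBSO)octyl]-9-borabicyclo[3.3.1]nonane | CCCCC[C@H](O[Si](C)(C)C(C)(C)C)CCB1C2CCCC1CCC2
F3 | step 3 | (S)-3-(TBSO)octan-1-ol | CCCCC[C@H](O[Si](C)(C)C(C)(C)C)CCO
F4 | step 3 | (S)-3-(TBSO)octanal | CCCCC[C@H](O[Si](C)(C)C(C)(C)C)CC=O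
F5 | step 3 | 2-[(3S)-3-(TBSO)octylidene]propanedioic acid | CCCCC[C@H](O[Si](C)(C)C(C)(C)C)CC=C(C(=O)O)C(=O)O
F6 | step 3 | (3E,5S)-5-(TBSO)dec-3-enoic acid | CCCCC[C@H](O[Si](C)(C)C(C)(C)C)/C=C/CC(=O)O
F7 | step 3 | (3E,5S)-5-(TBSO)dec-3-enoic pivalic anhydride | CCCCC[C@H](O[Si](C)(C)C(C)(C)C)/C=C/CC(=O)OC(=O)C(C)(C)C
F8 | step 6 | dibutylboron (Z)-enolate of 6 | C=C/C=C(\OB(CCCC)CCCC)N1[C@@H](Cc2ccccc2)COC1=O
F9 | step 6 | O-dibutylboryl aldolate of F10 | C=C[C@H](C(=O)N1[C@@H](Cc2ccccc2)COC1=O)[C@H](OB(CCCC)CCCC)CCOCc1ccc(OC)cc1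
F10 | step 6 | (S)-4-benzyl-3-[(2S,3R)-2-ethenyl-3-hydroxy-5-(PMBO)pentanoyl]-1,3-oxazolidin-2-one | C=C[C@H](C(=O)N1[C@@H](Cc2ccccc2)COC1=O)[C@H](O)CCOCc1ccc(OC)cc1
F11 | step 6 | (S)-4-benzyl-3-[(2S,3R)-2-ethenyl-3-(TBSO)-5-(PMBO)pentanoyl]-1,3-oxazolidin-2-one | C=C[C@H](C(=O)N1[C@@H](Cc2ccccc2)COC1=O)[C@H](O[Si](C)(C)C(C)(C)C)CCOCc1ccc(OC)cc1
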